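**Plan**
1. Retrosynthesis: the four-carbon tether (T1–T4, counted from the ring A carbinol carbon to the quaternary carbon of the bicyclo[2.2.2]octane) is cut at T1–T2 and T2–T3 around a dithiane at T2. This gives spiro-epoxide 14, silyl dithiane 29 and iodide 28; the aryl O–S bond, the C–S bonds and the O-benzyl bond are end-game operations.
2. Enabling feature: the ring A carbinol carbon is fully substituted, is flanked by the quaternary ring-fusion carbon and carries T1 as its only exocyclic CH2. An oxirane across carbinol carbon and T1 therefore offers one open CH2 to a carbanion and leaves the alkoxide 1,4 to silicon on T2; T3–T4 already sit as CH2CH2I on the east quaternary carbon.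
3. West half (steps 1–10): ring A comes from (S)-carvone (two α′-alkylations, conjugate reduction, isopropenyl to acetoxy); the oxepane (ring B) is closed by hydroalkoxylation in step 8; methylenation and epoxidation follow.
4. East half (steps 11–21): (1R)-(−)-nopol gives a verbenone-type enone, cuprate addition sets the quaternary carbon, the cyclobutane is cleaved, a radical alkenylation with nitrostyrene 18 builds the gem-dimethyl carbon, and a ketyl–olefin closure (step 19) forms the bicyclo[2.2.2]octan-1-ol.
5. Union in step 22, then desilylation, sulfation of the distal phenol, and Raney Ni removal of sulfur and benzyl (steps 23–25).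
6. Stereochemistry: west from C5 of carvone (alkylation anti to isopropenyl, Criegee shift with retention, equatorial methyl by equilibration, epoxidation anti to the angular methyl); east from the pinane bridgehead (cuprate anti to the gem-dimethyl bridge, cleft-controlled ketyl closure).

Key step: step 22

Assumption: the target is drawn as the free aryl hydrogen sulfate; it is carried as its sodium salt and protonated only in the last work-up.

**West half**

Step 1
Reactants: 1 (S)-carvone
Product: 3 trans-6-methylcarvone, via lithium dienolate 2 (not isolated)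
Conditions: LiN(i-Pr)2, THF, −78 °C; MeI, −78 → −20 °C
Reagents that add atoms: iodomethane, CI
Why: Kinetic α′-deprotonation and enolate methylation place the first carbon substituent on the future quaternary carbon, and the epimer ratio at that carbon is irrelevant because step 2 re-enolises it.

Step 2
Reactants: 3 trans-6-methylcarvone
Product: 5 6-methyl-6-propargylcarvone, via lithium dienolate 4 (not isolated)
Conditions: LiN(i-Pr)2, THF, −78 → −10 °C; DMPU, propargyl bromide, −78 °C → rt
Reagents that add atoms: 3-bromoprop-1-yne, C#CCBr
Why: Enolate alkylation by the reactive propargylic bromide should occur on the face opposite the neighbouring isopropenyl group, which fixes the quaternary carbon with methyl cis and the three-carbon arm trans to isopropenyl.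

Step 3
Reactants: 5 6-methyl-6-propargylcarvone
Product: 6 saturated propargyl ketone
Conditions: LiBH(s-Bu)3, THF, −78 °C; then H2O
Reagents that add atoms: none
Why: Conjugate hydride reduction of the β-unsubstituted enone, whose carbonyl is shielded by the quaternary neighbour, removes the ring alkene before ozonolysis; the new methyl-bearing carbon is epimerisable and should settle equatorial (away from the axial quaternary methyl) in the basic steps 7 and 9.

Step 4
Reactants: 6 saturated propargyl ketone
Product: 8 propargyl keto acetate, via methoxy hydroperoxide 7 (not isolated)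
Conditions: O3, NaHCO3, CH2Cl2/MeOH, −78 °C; then Ac2O, Et3N, DMAP (cat.), 0 → 40 °C
Reagents that add atoms: ozone, [O-][O+]=O; methanol, CO; acetic anhydride, CC(=O)OC(C)=O
Why: Ozonolysis of the 1,1-disubstituted alkene in methanol (the alkyne reacts far more slowly) followed by acylation triggers the Criegee rearrangement, in which the ring carbon migrates to oxygen with retention, so C5 of carvone becomes the oxygen-bearing ring-fusion carbon.

Step 5
Reactants: 8 propargyl keto acetate
Product: 9 keto aldehyde acetate
Conditions: [CpRu(NCMe)3]PF6 (5 mol %), 5,5′-bis(trifluoromethyl)-2,2′-bipyridine (5 mol %), NMP/H2O, 25 °C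
Reagents that add atoms: water, O
Why: Ruthenium-catalysed anti-Markovnikov hydration of the terminal alkyne (through a vinylidene) should give the aldehyde under neutral conditions that leave the ketone and the acetate untouched.

Step 6
Reactants: 9 keto aldehyde acetate
Product: 10 homoprenyl keto acetate
Conditions: i-PrPPh3I, n-BuLi, THF, 0 °C; then 9, −78 → 0 °C
Reagents that add atoms: isopropyltriphenylphosphonium iodide, CC(C)[P+](c1ccccc1)(c1ccccc1)c1ccccc1.[I-]
Why: Wittig olefination with the non-stabilised isopropylidene ylide is selective for the aldehyde over the ketone next to a quaternary carbon and installs the trisubstituted alkene whose far carbon becomes the gem-dimethyl ether carbon.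

Step 7
Reactants: 10 homoprenyl keto acetate
Product: 11 hydroxy ketone
Conditions: K2CO3 (cat.), MeOH, 0 °C
Reagents that add atoms: none
Why: Base-catalysed transesterification frees the secondary alcohol under conditions expected to be too mild for retro-aldol cleavage and equilibrates the α-methyl group to the equatorial position.

Step 8
Reactants: 11 hydroxy ketone
Product: 12 west ketone (trans-fused oxepane)
Conditions: Co(salen) (5 mol %), N-fluoro-2,4,6-trimethylpyridinium tetrafluoroborate, PhSiH3, PhCF3, 0 °C → rt
Reagents that add atoms: none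
Why: Mukaiyama-type hydrogen-atom transfer from a cobalt hydride to the trisubstituted alkene and oxidation of the tertiary radical give a tertiary cation that the ring hydroxyl captures (Markovnikov hydroalkoxylation), closing the 2,2-dimethyloxepane; the trans ring fusion follows from the existing trans relation of hydroxyl and side chain, and no new stereocentre forms.

Step 9
Reactants: 12 west ketone
Product: 13 exocyclic alkene
Conditions: Ph3PCH3Br, KOt-Bu, toluene, 90 °C
Reagents that add atoms: methyltriphenylphosphonium bromide, C[P+](c1ccccc1)(c1ccccc1)c1ccccc1.[Br-]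
Why: Wittig methylenation under forcing conditions should convert the hindered ketone into the exocyclic alkene, and any epimerisation at the adjacent methyl-bearing carbon returns the equatorial epimer, which avoids a 1,3-diaxial methyl pair.

Step 10
Reactants: 13 exocyclic alkene
Product: 14 west spiro-epoxide
Conditions: mCPBA, NaHCO3, CH2Cl2, 0 °C
Reagents that add atoms: 3-chloroperoxybenzoic acid, OOC(=O)c1cccc(Cl)c1
Why: Prilezhaev epoxidation should take the face of the exocyclic alkene opposite the axial angular methyl on the adjacent ring-fusion carbon, so the oxirane oxygen ends axial and anti to that methyl, which is the configuration of the target carbinol.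

**Aryl nitroalkene**

Step 11
Reactants: 15 2,5-dihydroxybenzaldehyde
Product: 16 2-hydroxy-5-(triisopropylsilyloxy)benzaldehyde
Conditions: i-Pr3SiCl, imidazole, CH2Cl2, 0 °C
Reagents that add atoms: chlorotriisopropylsilane, CC(C)[Si](Cl)(C(C)C)C(C)C
Why: Silylation is selective for the 5-hydroxyl because the 2-hydroxyl is hydrogen-bonded to the aldehyde and less nucleophilic.

Step 12
Reactants: 16 2-hydroxy-5-(triisopropylsilyloxy)benzaldehyde
Product: 17 2-(benzyloxy)-5-(triisopropylsilyloxy)benzaldehyde
Conditions: BnBr, K2CO3, acetone, 56 °C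
Reagents that add atoms: benzyl bromide, BrCc1ccccc1
Why: Williamson etherification of the remaining phenol installs the group that masks the proximal phenol until the last step.

Step 13
Reactants: 17 2-(benzyloxy)-5-(triisopropylsilyloxy)benzaldehyde
Product: 18 (E)-nitrostyrene
Conditions: MeNO2, NH4OAc, AcOH, 90 °C
Reagents that add atoms: nitromethane, C[N+](=O)[O-]
Why: Henry condensation (nitroaldol addition and dehydration) gives the E-nitroalkene that serves as the radical acceptor in step 18.

**East half**

Step 14
Reactants: 19 (1R)-(−)-nopol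
Product: 20 nopyl chloride
Conditions: PPh3, N-chlorosuccinimide, THF, 0 °C → rt
Reagents that add atoms: N-chlorosuccinimide, ClN1C(=O)CCC1=O
Why: Appel-type chlorination replaces the primary hydroxyl without acid, so the acid-labile pinene skeleton survives, and the chloride stays inert until the Finkelstein exchange of step 21.

Step 15
Reactants: 20 nopyl chloride
Product: 21 bicyclic enone
Conditions: CrO3, 3,5-dimethylpyrazole, CH2Cl2, −20 °C
Reagents that add atoms: chromium trioxide, O=[Cr](=O)=O
Why: Allylic oxidation of the ring CH2 (the α-pinene-to-verbenone transformation) should give the enone, the ring methylene being favoured over the side-chain CH2, which is deactivated by the β-chlorine.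

Step 16
Reactants: 21 bicyclic enone
Product: 22 4,4-disubstituted nopinone
Conditions: CuI, MeLi (2 equiv), Et2O, 0 °C; then 21, −78 → 0 °C; then H2O
Reagents that add atoms: lithium dimethylcuprate (from CuI and MeLi), [Li+].C[Cu-]C
Why: Gilman conjugate addition delivers methyl to the β-carbon from the face of the CH2 bridge, opposite the gem-dimethyl bridge, so the chloroethyl group ends on the side of the gem-dimethyl carbon as the east quaternary centre requires.

Step 17
Reactants: 22 4,4-disubstituted nopinone
Product: 24 isopropenyl cyclohexanone, via bromo ketone 23 (not isolated)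
Conditions: HBr (33% in AcOH), CH2Cl2, 0 °C; evaporation; then DBU, toluene, 80 °C
Reagents that add atoms: none
Why: Acid-induced heterolysis of the strained cyclobutane bond between the α-bridgehead and the gem-dimethyl carbon (the classical nopinone-to-menthanone cleavage) gives the tertiary bromide, and E2 elimination should take a methyl hydrogen because the tetrasubstituted alternative suffers allylic strain against the neighbouring quaternary carbon; both ring stereocentres are untouched.

Step 18
Reactants: 24 isopropenyl cyclohexanone; 18 (E)-nitrostyrene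
Product: 25 styrenyl ketone
Conditions: Fe(acac)3 (30 mol %), PhSiH3, EtOH, 60 °C
Reagents that add atoms: none
Why: Hydrogen-atom transfer from an iron hydride turns the isopropenyl group into a tertiary radical that adds to the nitro-bearing carbon of 18 and expels NO2 (radical addition–elimination), which forms the gem-dimethyl quaternary carbon and the E-styrene.

Step 19
Reactants: 25 styrenyl ketone
Product: 26 bicyclo[2.2.2]octan-1-ol
Conditions: SmI2, HMPA, t-BuOH, THF, 0 °C → rt
Reagents that add atoms: none
Why: SmI2 ketyl–olefin cyclisation (6-exo-trig onto the styrene carbon remote from the arene, then reduction and protonation of the benzylic radical) closes the third bridge; the bridgehead carbinol is fixed by the cage, and the arylvinyl group should occupy the open cleft beside the CH2CH2 bridge and not the cleft crowded by the chloroethyl group, which sets the benzyl-bearing carbon.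

Step 20
Reactants: 26 bicyclo[2.2.2]octan-1-ol
Product: 27 triethylsilyl ether
Conditions: Et3SiOTf, 2,6-lutidine, CH2Cl2, −78 → 0 °C
Reagents that add atoms: triethylsilyl trifluoromethanesulfonate, CC[Si](CC)(CC)OS(=O)(=O)C(F)(F)F
Why: Silyl triflate silylation caps the tertiary bridgehead alcohol so that it cannot quench the carbanion of step 22.

Step 21
Reactants: 27 triethylsilyl ether
Product: 28 east iodide
Conditions: NaI, 2-butanone, 80 °C
Reagents that add atoms: sodium iodide, [Na+].[I-]
Why: Finkelstein exchange at the unhindered primary carbon converts the chloride into the iodide needed as the second electrophile.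

**Union and end game**

Step 22
Reactants: 29 2-(tert-butyldimethylsilyl)-1,3-dithiane; 14 west spiro-epoxide; 28 east iodide
Product: 33 dithiane-linked silyl ether (full carbon skeleton), via lithiated silyl dithiane 30 (not isolated), via lithium alkoxide adduct 31 (not isolated), via Brook-shifted dithianyl anion 32 (not isolated)
Conditions: 29, t-BuLi, Et2O, −78 → −45 °C; 14, Et2O, −78 → 0 °C; then 28, HMPA, Et2O/THF, −78 °C → rt
Reagents that add atoms: none
Why: t-BuLi lithiates 29 at C2, and in ether the anion 30 opens oxirane 14 by SN2 at its CH2 to give alkoxide 31 (bond T1–T2). Addition of HMPA and iodide 28 triggers the 1,4-Brook shift of silicon from carbon to the tertiary alkoxide, which protects the carbinol and regenerates a dithiane-stabilised carbanion 32 on the same carbon; this anion is alkylated by the primary iodide (bond T2–T3). The closest known reaction is the solvent-gated anion relay coupling of 2-silyl-1,3-dithianes with an epoxide and a second electrophile. No ring closes and no stereocentre is created; the carbinol configuration is that of the oxirane oxygen set in step 10 and is untouched because substitution occurs at CH2. The step needs regioselective epoxide opening and a Brook shift that waits for the polar co-solvent: the fully substituted spiro carbon secures the first, and the tert-butyldimethylsilyl group in ether secures the second, so 32 cannot consume a second oxirane. The silyl ethers and the benzyl ether of 28 should be inert to the carbanion at low temperature.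

Step 23
Reactants: 33 dithiane-linked silyl ether
Product: 34 dithiane diol phenol
Conditions: Bu4NF, THF, 60 °C
Reagents that add atoms: none
Why: Fluoride-induced desilylation removes the aryl triisopropylsilyl, the bridgehead triethylsilyl and, on heating, the hindered tertiary tert-butyldimethylsilyl group, while the dithiane and the benzyl ether stay.

Step 24
Reactants: 34 dithiane diol phenol
Product: 35 sodium aryl sulfate
Conditions: SO3·pyridine, pyridine, rt; then aq. NaHCO3
Reagents that add atoms: sulfur trioxide–pyridine complex, [O-]S(=O)(=O)[n+]1ccccc1; sodium hydrogen carbonate, [Na+].OC([O-])=O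
Why: O-Sulfation with the SO3 complex is selective for the one free phenol because the two hindered tertiary alcohols react far more slowly, and the proximal phenol is still benzylated.

Step 25
Reactants: 35 sodium aryl sulfate
Product: 37 target CNP0255133.1, via sodium sulfate salt 36 (not isolated)
Conditions: Raney Ni (W-2), H2 (1 atm), EtOH, rt; then cold 0.1 M HCl to pH 3, n-BuOH extraction
Reagents that add atoms: none
Why: Raney Ni desulfurisation turns the dithiane carbon into the tether CH2 and hydrogenolyses the aryl benzyl ether, while the hexavalent sulfur of the sulfate monoester has no lone pair for nickel and should survive; brief cold acidification gives the hydrogen sulfate.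

**Compound list**

1 | (S)-(+)-carvone, (5S)-2-methyl-5-(prop-1-en-2-yl)cyclohex-2-en-1-one | CC1=CC[C@H](C(C)=C)CC1=O | starting material
2 | lithium cross-conjugated dienolate of 1 (not isolated) | [Li+].CC1=CC[C@H](C(C)=C)C=C1[O-] | intermediate
3 | (5S,6R)-2,6-dimethyl-5-(prop-1-en-2-yl)cyclohex-2-en-1-one (trans-6-methylcarvone; the cis epimer converges in step 2) | CC1=CC[C@H](C(C)=C)[C@@H](C)C1=O | intermediate
4 | lithium dienolate of 3 (not isolated) | [Li+].CC1=CC[C@H](C(C)=C)C(C)=C1[O-] | intermediate
5 | (5R,6R)-2,6-dimethyl-5-(prop-1-en-2-yl)-6-(prop-2-yn-1-yl)cyclohex-2-en-1-one (propargyl trans to isopropenyl) | CC1=CC[C@H](C(C)=C)[C@@](C)(CC#C)C1=O | intermediate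
6 | (2R,3R,6S)-2,6-dimethyl-3-(prop-1-en-2-yl)-2-(prop-2-yn-1-yl)cyclohexan-1-one (6-methyl equatorial) | C[C@H]1CC[C@H](C(C)=C)[C@@](C)(CC#C)C1=O | intermediate
7 | 3-(1-hydroperoxy-1-methoxyethyl)-2,6-dimethyl-2-(prop-2-yn-1-yl)cyclohexan-1-one, ring configuration as in 6 (not isolated) | C[C@H]1CC[C@H](C(C)(OC)OO)[C@@](C)(CC#C)C1=O | intermediate
8 | (1S,2R,4S)-2,4-dimethyl-3-oxo-2-(prop-2-yn-1-yl)cyclohexyl acetate | C[C@H]1CC[C@H](OC(C)=O)[C@@](C)(CC#C)C1=O | intermediate
9 | (1S,2R,4S)-2,4-dimethyl-3-oxo-2-(3-oxopropyl)cyclohexyl acetate | C[C@H]1CC[C@H](OC(C)=O)[C@@](C)(CCC=O)C1=O | intermediate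
10 | (1S,2R,4S)-2,4-dimethyl-2-(4-methylpent-3-en-1-yl)-3-oxocyclohexyl acetate | C[C@H]1CC[C@H](OC(C)=O)[C@@](C)(CCC=C(C)C)C1=O | intermediate
11 | (2R,3S,6S)-3-hydroxy-2,6-dimethyl-2-(4-methylpent-3-en-1-yl)cyclohexan-1-one | C[C@H]1CC[C@H](O)[C@@](C)(CCC=C(C)C)C1=O | intermediate
12 | (5aR,7S,9aS)-2,2,5a,7-tetramethyloctahydro-1-benzoxepin-6(2H)-one (trans ring fusion) | C[C@H]1CC[C@@H]2OC(C)(C)CCC[C@@]2(C)C1=O | intermediate
13 | (5aS,7S,9aS)-2,2,5a,7-tetramethyl-6-methylidenedecahydro-1-benzoxepine | C[C@H]1CC[C@@H]2OC(C)(C)CCC[C@@]2(C)C1=C | intermediate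
14 | (5aR,6S,7S,9aS)-2,2,5a,7-tetramethyloctahydro-2H-spiro[1-benzoxepine-6,2′-oxirane] (oxirane oxygen axial, anti to the 5a-methyl) | C[C@H]1CC[C@@H]2OC(C)(C)CCC[C@@]2(C)[C@]13CO3 | intermediate
15 | 2,5-dihydroxybenzaldehyde | O=Cc1cc(O)ccc1O | starting material
16 | 2-hydroxy-5-(triisopropylsilyloxy)benzaldehyde | O=Cc1cc(O[Si](C(C)C)(C(C)C)C(C)C)ccc1O | intermediate
17 | 2-(benzyloxy)-5-(triisopropylsilyloxy)benzaldehyde | O=Cc1cc(O[Si](C(C)C)(C(C)C)C(C)C)ccc1OCc1ccccc1 | intermediate
18 | (E)-1-(benzyloxy)-2-(2-nitroethenyl)-4-(triisopropylsilyloxy)benzene | [O-][N+](=O)/C=C/c1cc(O[Si](C(C)C)(C(C)C)C(C)C)ccc1OCc1ccccc1 | intermediate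
19 | (1R)-(−)-nopol, 2-[(1R,5S)-6,6-dimethylbicyclo[3.1.1]hept-2-en-2-yl]ethan-1-ol | OCCC1=CC[C@H]2C[C@@H]1C2(C)C | starting material
20 | (1R,5S)-2-(2-chloroethyl)-6,6-dimethylbicyclo[3.1.1]hept-2-ene | ClCCC1=CC[C@H]2C[C@@H]1C2(C)C | intermediate
21 | (1S,5R)-4-(2-chloroethyl)-6,6-dimethylbicyclo[3.1.1]hept-3-en-2-one | ClCCC1=CC(=O)[C@H]2C[C@@H]1C2(C)C | intermediate
22 | (1S,4S,5S)-4-(2-chloroethyl)-4,6,6-trimethylbicyclo[3.1.1]heptan-2-one (4-methyl on the face of the CH2 bridge) | ClCC[C@]1(C)CC(=O)[C@H]2C[C@@H]1C2(C)C | intermediate
23 | 4-(2-bromopropan-2-yl)-3-(2-chloroethyl)-3-methylcyclohexan-1-one, configuration as in 24 (not isolated) | ClCC[C@]1(C)CC(=O)CC[C@@H]1C(C)(C)Br | intermediate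
24 | (3S,4R)-3-(2-chloroethyl)-3-methyl-4-(prop-1-en-2-yl)cyclohexan-1-one (chloroethyl cis to isopropenyl) | ClCC[C@]1(C)CC(=O)CC[C@@H]1C(C)=C | intermediate
25 | 4-[(E)-4-aryl-2-methylbut-3-en-2-yl]-3-(2-chloroethyl)-3-methylcyclohexan-1-one, ring configuration as in 24, aryl = 2-(benzyloxy)-5-(triisopropylsilyloxy)phenyl | ClCC[C@]1(C)CC(=O)CC[C@@H]1C(C)(C)/C=C/c1cc(O[Si](C(C)C)(C(C)C)C(C)C)ccc1OCc1ccccc1 | intermediate
26 | 2-[2-(benzyloxy)-5-(triisopropylsilyloxy)benzyl]-5-(2-chloroethyl)-3,3,5-trimethylbicyclo[2.2.2]octan-1-ol (benzyl group and 5-methyl both on the side of the C7–C8 bridge) | ClCC[C@]1(C)C[C@@]2(O)CC[C@@H]1C(C)(C)[C@@H]2Cc1cc(O[Si](C(C)C)(C(C)C)C(C)C)ccc1OCc1ccccc1 | intermediate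
27 | triethylsilyl ether of 26 | ClCC[C@]1(C)C[C@@]2(O[Si](CC)(CC)CC)CC[C@@H]1C(C)(C)[C@@H]2Cc1cc(O[Si](C(C)C)(C(C)C)C(C)C)ccc1OCc1ccccc1 | intermediate
28 | east iodide, the 5-(2-iodoethyl) analogue of 27 | ICC[C@]1(C)C[C@@]2(O[Si](CC)(CC)CC)CC[C@@H]1C(C)(C)[C@@H]2Cc1cc(O[Si](C(C)C)(C(C)C)C(C)C)ccc1OCc1ccccc1 | intermediate
29 | 2-(tert-butyldimethylsilyl)-1,3-dithiane | CC(C)(C)[Si](C)(C)C1SCCCS1 | starting material
30 | 2-lithio-2-(tert-butyldimethylsilyl)-1,3-dithiane (not isolated) | [Li+].CC(C)(C)[Si](C)(C)[C-]1SCCCS1 | intermediate
31 | lithium alkoxide from opening of 14 at CH2 by 30, silicon still on the dithiane carbon (not isolated) | [Li+].C[C@H]1CC[C@@H]2OC(C)(C)CCC[C@@]2(C)[C@]1([O-])CC1(SCCCS1)[Si](C)(C)C(C)(C)C | intermediate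
32 | 2-lithio-1,3-dithiane carrying the O-silylated west half (after 1,4-Brook shift; not isolated) | [Li+].C[C@H]1CC[C@@H]2OC(C)(C)CCC[C@@]2(C)[C@]1(O[Si](C)(C)C(C)(C)C)C[C-]1SCCCS1 | intermediate
33 | coupled product: dithiane at T2, tert-butyldimethylsilyl ether on the ring A carbinol, triethylsilyl ether on the bridgehead, aryl OTIPS and OBn | C[C@H]1CC[C@@H]2OC(C)(C)CCC[C@@]2(C)[C@]1(O[Si](C)(C)C(C)(C)C)CC1(SCCCS1)CC[C@]1(C)C[C@@]2(O[Si](CC)(CC)CC)CC[C@@H]1C(C)(C)[C@@H]2Cc1cc(O[Si](C(C)C)(C(C)C)C(C)C)ccc1OCc1ccccc1 | intermediate
34 | desilylated dithiane: two tertiary alcohols, free distal phenol, benzyl ether on the proximal phenol | C[C@H]1CC[C@@H]2OC(C)(C)CCC[C@@]2(C)[C@]1(O)CC1(SCCCS1)CC[C@]1(C)C[C@@]2(O)CC[C@@H]1C(C)(C)[C@@H]2Cc1cc(O)ccc1OCc1ccccc1 | intermediate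
35 | sodium salt of the distal aryl sulfate of 34 | [Na+].C[C@H]1CC[C@@H]2OC(C)(C)CCC[C@@]2(C)[C@]1(O)CC1(SCCCS1)CC[C@]1(C)C[C@@]2(O)CC[C@@H]1C(C)(C)[C@@H]2Cc1cc(OS(=O)(=O)[O-])ccc1OCc1ccccc1 | intermediate
36 | sodium salt of the target (not isolated) | [Na+].C[C@H]1CC[C@@H]2OC(C)(C)CCC[C@@]2(C)[C@]1(O)CCCC[C@]1(C)C[C@@]2(O)CC[C@@H]1C(C)(C)[C@@H]2Cc1cc(OS(=O)(=O)[O-])ccc1O | intermediate
37 | CNP0255133.1 | C[C@H]1CC[C@@H]2OC(C)(C)CCC[C@@]2(C)[C@]1(O)CCCC[C@]1(C)C[C@@]2(O)CC[C@@H]1C(C)(C)[C@@H]2Cc1cc(OS(=O)(=O)O)ccc1O | target

**Step count and risks**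

Total: 25 steps. Longest linear sequence: 14 steps (steps 1–10 and 22–25).

Step 19. The ketyl may be reduced on to the secondary alcohol or dimerise before the ring reaches the boat-like geometry that 1,4-bridging demands, and the arylvinyl group may enter the wrong cleft, which would give poor facial selectivity at the benzyl-bearing carbon. The fallback sets out from 25 and comes back at 26 by a polar ring closure: BF3·OEt2 and Et3SiH in CH2Cl2 at −78 °C (reductive Prins reaction), in which the electron-rich styrene attacks the activated ketone through the same carbon and the o-alkoxybenzyl cation is reduced by the silane. This fallback makes no new compound (F0).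

Step 22. Attack of the bulky silyl dithiane anion on the neopentyl-like oxirane CH2 may be slow, and silyl transfer to the congested tertiary alkoxide may lag, so that the relay anion never forms and the iodide is left unconsumed. The fallback sets out from 14 and comes back at 33, making the same two bonds one after the other. The smaller 2-lithio-1,3-dithiane (1,3-dithiane, n-BuLi, THF, −30 °C → rt) opens 14 to the hydroxy dithiane F1. Silylation with t-BuMe2SiOTf and 2,6-lutidine gives the silyl ether F2. Deprotonation with t-BuLi in THF/HMPA at −78 °C and alkylation with 28 (Corey–Seebach alkylation) then give 33.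

Step 8. The tertiary radical or cation may be lost to alkene isomers or to simple hydrogenation before the hindered secondary hydroxyl closes the seven-membered ring. The fallback sets out from 11 and comes back at 12 by an ionic two-step route: oxymercuration with Hg(O2CCF3)2 in CH2Cl2 at 0 °C (Markovnikov attack of the hydroxyl on the mercurinium ion of divalent mercury) gives the organomercurial trifluoroacetate F3, and Bu3SnH with AIBN in toluene at 80 °C removes mercury without touching the ketone.

**Further compounds**

F0 | step 19 | none | none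
F1 | step 22 | hydroxy dithiane from 14 and 2-lithio-1,3-dithiane (tertiary alcohol, dithiane CH at T2) | C[C@H]1CC[C@@H]2OC(C)(C)CCC[C@@]2(C)[C@]1(O)CC1SCCCS1
F2 | step 22 | tert-butyldimethylsilyl ether of F1 | C[C@H]1CC[C@@H]2OC(C)(C)CCC[C@@]2(C)[C@]1(O[Si](C)(C)C(C)(C)C)CC1SCCCS1
F3 | step 8 | 3-(trifluoroacetoxymercurio) derivative of 12 (mercury on the oxepane CH next to the gem-dimethyl carbon) | C[C@H]1CC[C@@H]2OC(C)(C)C([Hg]OC(=O)C(F)(F)F)CC[C@@]2(C)C1=O
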